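**Retrosynthetic overview**
- Feature: ring B (C1 bearing the benzylic CH2, C3–OH, C4–acyl, C5–OH, C2 and C6 unsubstituted) is a 2-acylresorcinol whose only carbon substituent sits para to the acyl group. C1, C2, C3 and C6 map onto a vinylketene, and C4 and C5 onto an oxygenated alkyne.
- Last disconnections: the O–CH3 bond at C5 (chelation-directed cleavage) and both aryl ketones, which are traced back to silyl-protected benzylic carbinols.
- Key disconnection: C3–C4 and C5–C6 of ring B (C2–C3 is re-formed on closure), leading to a 3-substituted cyclobutenone and a 1-methoxyalkyne that carries the masked acyl chain.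
- Cyclobutenone: anisaldehyde, homopropargylic silyl ether, dichloroketene [2+2], zinc dechlorination. Alkyne: lithium methoxyacetylide plus 4-methylpentanal, then silylation.
- Ring order: ring A is bought, the four-membered ring is built as a relay, and ring B is formed last from it in the benzannulation.

Key step: step 7

Remark on the chemistry: the target is achiral, so the two carbinol centres that serve as masked ketones are carried racemic (as diastereomer mixtures after step 7) and are erased in step 9.

**Route**

Step 1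
Reactants: 1 4-methoxybenzaldehyde; 2 propargyl bromide
Product: 4 1-(4-methoxyphenyl)but-3-yn-1-ol (racemic), via allenylzinc bromide 3 (not isolated)
Conditions: Zn dust (activated), THF, 0 °C → rt; then sat. aq NH4Cl
Reagents that add atoms: none
Why: Zinc Barbier propargylation, in which zinc inserts into the C–Br bond to give allenylzinc bromide that adds to the aldehyde through its γ-carbon (SE2′) to give the homopropargylic alcohol; the carbinol centre forms without control (racemic), which is acceptable because it becomes a ketone in step 9.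

Step 2
Reactants: 4 1-(4-methoxyphenyl)but-3-yn-1-ol
Product: 5 tert-butyl{[1-(4-methoxyphenyl)but-3-yn-1-yl]oxy}dimethylsilane (racemic)
Conditions: TBSCl, imidazole, DMF, rt
Reagents that add atoms: tert-butyldimethylsilyl chloride, CC(C)(C)[Si](C)(C)Cl
Why: Standard imidazole-promoted O-silylation of a secondary alcohol, which masks the future ketone so that nothing enolisable or electrophilic is present during the ketene steps.

Step 3
Reactants: 5 tert-butyl{[1-(4-methoxyphenyl)but-3-yn-1-yl]oxy}dimethylsilane; 6 trichloroacetyl chloride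
Product: 8 3-[2-(tert-butyldimethylsilyloxy)-2-(4-methoxyphenyl)ethyl]-4,4-dichlorocyclobut-2-en-1-one (racemic), via dichloroketene 7 (not isolated)
Conditions: Zn–Cu couple, Et2O–DME, rt, slow addition of 6
Reagents that add atoms: none
Why: Ketene–alkyne [2+2] cycloaddition, in which dichloroketene from zinc dechlorination of the acid chloride bonds its carbonyl carbon to the unsubstituted alkyne carbon to give the 3-substituted 4,4-dichlorocyclobutenone, while DME ties up ZnCl2 so that the ionisable benzylic silyl ether should be spared.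

Step 4
Reactants: 8 3-[2-(tert-butyldimethylsilyloxy)-2-(4-methoxyphenyl)ethyl]-4,4-dichlorocyclobut-2-en-1-one
Product: 9 3-[2-(tert-butyldimethylsilyloxy)-2-(4-methoxyphenyl)ethyl]cyclobut-2-en-1-one (racemic)
Conditions: Zn dust, AcOH, TMEDA, EtOH, 0 °C → rt
Reagents that add atoms: none
Why: Reductive dechlorination of an α,α-dichloroketone by zinc in TMEDA-buffered acetic acid (zinc enolate formation and protonation, twice), conditions established for 4,4-dichlorocyclobutenones that leave the ring C=C and the silyl ether untouched.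

Step 5
Reactants: 10 chloroacetaldehyde dimethyl acetal; 11 4-methylpentanal
Product: 13 1-methoxy-6-methylhept-1-yn-3-ol (racemic), via lithium methoxyacetylide 12 (not isolated)
Conditions: LiNEt2 (3.1 equiv, from Et2NH and n-BuLi), THF, 0 °C; then 11, −78 → 0 °C; aq NaHCO3
Reagents that add atoms: none
Why: Double elimination (methanol, then HCl) and deprotonation of the chloroacetal by the lithium amide gives lithium methoxyacetylide, which undergoes acetylide 1,2-addition to the aldehyde; the propargylic carbinol forms racemic and is oxidised later.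

Step 6
Reactants: 13 1-methoxy-6-methylhept-1-yn-3-ol
Product: 14 tert-butyl[(1-methoxy-6-methylhept-1-yn-3-yl)oxy]dimethylsilane (racemic)
Conditions: TBSCl, imidazole, DMF, rt; chromatography on Et3N-deactivated silica
Reagents that add atoms: tert-butyldimethylsilyl chloride, CC(C)(C)[Si](C)(C)Cl
Why: Imidazole-promoted O-silylation under basic conditions, which avoids the acid-triggered Meyer–Schuster rearrangement of the ynol ether carbinol and gives a partner free of acidic protons for the ketene.

Step 7
Reactants: 9 3-[2-(tert-butyldimethylsilyloxy)-2-(4-methoxyphenyl)ethyl]cyclobut-2-en-1-one; 14 tert-butyl[(1-methoxy-6-methylhept-1-yn-3-yl)oxy]dimethylsilane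
Product: 19 2-[1-(tert-butyldimethylsilyloxy)-4-methylpentyl]-5-[2-(tert-butyldimethylsilyloxy)-2-(4-methoxyphenyl)ethyl]-3-methoxyphenol (diastereomer mixture), via vinylketene 15 (not isolated), via vinylcyclobutenone 16 (not isolated), via dienylketene 17 (not isolated), via cyclohexadienone 18 (not isolated)
Conditions: 14 (1.3 equiv), degassed toluene, 80 °C then 110 °C, sealed tube
Reagents that add atoms: none
Why: Danheiser benzannulation, in which 9 undergoes four-electron electrocyclic opening at 80 °C to vinylketene 15, whose electrophilic ketene carbon is attacked by the oxygen-free carbon of ynol ether 14 in a [2+2] cycloaddition that forms C3–C4 and C5–C6 and gives vinylcyclobutenone 16. A second four-electron opening gives dienylketene 17, and ring B is closed by a thermal six-electron electrocyclisation that re-forms C2–C3 to give cyclohexadienone 18, which tautomerises to the phenol. The closest known reaction type is the thermal benzannulation of 3-alkylcyclobutenones with 1-methoxy- and 1-siloxyalkynes to 2,5-disubstituted resorcinol monoethers. No stereocentre is created, and the two silyl ether centres pass through unchanged as a diastereomer mixture. The selectivity needed is the orientation of the ketene–alkyne [2+2], and it is secured by the polarisation of the methoxyalkyne, so the masked acyl chain lands at C4 between the two oxygens and the cyclobutenone substituent lands at C1, para to it. Both ketones are present only as silyl ethers, so no enolisable or electrophilic carbonyl competes for the ketene, and the slight excess of 14 limits acylation of the product phenol by 15.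

Step 8
Reactants: 19 2-[1-(tert-butyldimethylsilyloxy)-4-methylpentyl]-5-[2-(tert-butyldimethylsilyloxy)-2-(4-methoxyphenyl)ethyl]-3-methoxyphenol
Product: 20 2-(1-hydroxy-4-methylpentyl)-5-[2-hydroxy-2-(4-methoxyphenyl)ethyl]-3-methoxyphenol (diastereomer mixture)
Conditions: TBAF (4 equiv), THF, 0 °C → rt; pH 7 buffer work-up
Reagents that add atoms: none
Why: Fluoride-mediated Si–O cleavage frees both secondary benzylic carbinols without acid, which matters because the doubly ortho-oxygenated benzylic alcohol would ionise under acidic conditions; the configuration at both carbinols is irrelevant.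

Step 9
Reactants: 20 2-(1-hydroxy-4-methylpentyl)-5-[2-hydroxy-2-(4-methoxyphenyl)ethyl]-3-methoxyphenol
Product: 21 1-{2-hydroxy-6-methoxy-4-[2-(4-methoxyphenyl)-2-oxoethyl]phenyl}-4-methylpentan-1-one
Conditions: activated MnO2 (large excess), CH2Cl2, rt
Reagents that add atoms: none
Why: Chemoselective MnO2 oxidation of benzylic alcohols, in which both carbinols sit on electron-rich rings and should be oxidised to aryl ketones on the oxide surface while the phenol and the doubly activated CH2 are left, and both stereocentres are erased.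

Step 10
Reactants: 21 1-{2-hydroxy-6-methoxy-4-[2-(4-methoxyphenyl)-2-oxoethyl]phenyl}-4-methylpentan-1-one
Product: 22 1-{2,6-dihydroxy-4-[2-(4-methoxyphenyl)-2-oxoethyl]phenyl}-4-methylpentan-1-one (CNP0142242.0)
Conditions: BCl3 (3 equiv, 1 M in CH2Cl2), CH2Cl2, −78 → 0 °C; then H2O
Reagents that add atoms: none
Why: Chelation-directed Lewis acid ether cleavage, in which BCl3 held between the ring B ketone oxygen and the ortho methoxy oxygen delivers chloride to that methyl group only, so the C5–OMe is cleaved while the unchelated methoxy of ring A survives, and aqueous work-up hydrolyses the aryl borate to the target.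

**Compound list**
1 | 4-methoxybenzaldehyde | COc1ccc(C=O)cc1 | starting material
2 | propargyl bromide | BrCC#C | starting material
3 | allenylzinc bromide | C=C=C[Zn]Br | intermediate (not isolated)
4 | 1-(4-methoxyphenyl)but-3-yn-1-ol (racemic) | COc1ccc(C(O)CC#C)cc1 | intermediate
5 | tert-butyl{[1-(4-methoxyphenyl)but-3-yn-1-yl]oxy}dimethylsilane (racemic) | COc1ccc(C(CC#C)O[Si](C)(C)C(C)(C)C)cc1 | intermediate
6 | trichloroacetyl chloride | ClC(=O)C(Cl)(Cl)Cl | starting material
7 | dichloroketene | O=C=C(Cl)Cl | intermediate (not isolated)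
8 | 3-[2-(tert-butyldimethylsilyloxy)-2-(4-methoxyphenyl)ethyl]-4,4-dichlorocyclobut-2-en-1-one (racemic) | COc1ccc(C(CC2=CC(=O)C2(Cl)Cl)O[Si](C)(C)C(C)(C)C)cc1 | intermediate
9 | 3-[2-(tert-butyldimethylsilyloxy)-2-(4-methoxyphenyl)ethyl]cyclobut-2-en-1-one (racemic) | COc1ccc(C(CC2=CC(=O)C2)O[Si](C)(C)C(C)(C)C)cc1 | intermediate
10 | chloroacetaldehyde dimethyl acetal (2-chloro-1,1-dimethoxyethane) | COC(CCl)OC | starting material
11 | 4-methylpentanal | CC(C)CCC=O | starting material
12 | lithium methoxyacetylide | [Li]C#COC | intermediate (not isolated)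
13 | 1-methoxy-6-methylhept-1-yn-3-ol (racemic) | COC#CC(O)CCC(C)C | intermediate
14 | tert-butyl[(1-methoxy-6-methylhept-1-yn-3-yl)oxy]dimethylsilane (racemic) | COC#CC(CCC(C)C)O[Si](C)(C)C(C)(C)C | intermediate
15 | 5-(tert-butyldimethylsilyloxy)-5-(4-methoxyphenyl)-3-methylidenepent-1-en-1-one (vinylketene, racemic) | O=C=CC(=C)CC(O[Si](C)(C)C(C)(C)C)c1ccc(OC)cc1 | intermediate (not isolated)
16 | 2-[1-(tert-butyldimethylsilyloxy)-4-methylpentyl]-4-[4-(tert-butyldimethylsilyloxy)-4-(4-methoxyphenyl)but-1-en-2-yl]-3-methoxycyclobut-2-en-1-one (diastereomer mixture) | O=C1C(C(CCC(C)C)O[Si](C)(C)C(C)(C)C)=C(OC)C1C(=C)CC(O[Si](C)(C)C(C)(C)C)c1ccc(OC)cc1 | intermediate (not isolated)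
17 | (3E)-2-[1-(tert-butyldimethylsilyloxy)-4-methylpentyl]-7-(tert-butyldimethylsilyloxy)-3-methoxy-7-(4-methoxyphenyl)-5-methylidenehepta-1,3-dien-1-one (dienylketene, ketene and vinyl groups cis across C3=C4, diastereomer mixture) | O=C=C(C(CCC(C)C)O[Si](C)(C)C(C)(C)C)/C(OC)=C\C(=C)CC(O[Si](C)(C)C(C)(C)C)c1ccc(OC)cc1 | intermediate (not isolated)
18 | 2-[1-(tert-butyldimethylsilyloxy)-4-methylpentyl]-5-[2-(tert-butyldimethylsilyloxy)-2-(4-methoxyphenyl)ethyl]-3-methoxycyclohexa-2,4-dien-1-one (diastereomer mixture) | O=C1CC(CC(O[Si](C)(C)C(C)(C)C)c2ccc(OC)cc2)=CC(OC)=C1C(CCC(C)C)O[Si](C)(C)C(C)(C)C | intermediate (not isolated)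
19 | 2-[1-(tert-butyldimethylsilyloxy)-4-methylpentyl]-5-[2-(tert-butyldimethylsilyloxy)-2-(4-methoxyphenyl)ethyl]-3-methoxyphenol (diastereomer mixture) | COc1ccc(C(Cc2cc(O)c(C(CCC(C)C)O[Si](C)(C)C(C)(C)C)c(OC)c2)O[Si](C)(C)C(C)(C)C)cc1 | intermediate
20 | 2-(1-hydroxy-4-methylpentyl)-5-[2-hydroxy-2-(4-methoxyphenyl)ethyl]-3-methoxyphenol (diastereomer mixture) | COc1ccc(C(O)Cc2cc(O)c(C(O)CCC(C)C)c(OC)c2)cc1 | intermediate
21 | 1-{2-hydroxy-6-methoxy-4-[2-(4-methoxyphenyl)-2-oxoethyl]phenyl}-4-methylpentan-1-one | COc1ccc(C(=O)Cc2cc(O)c(C(=O)CCC(C)C)c(OC)c2)cc1 | intermediate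
22 | 1-{2,6-dihydroxy-4-[2-(4-methoxyphenyl)-2-oxoethyl]phenyl}-4-methylpentan-1-one (CNP0142242.0, achiral) | COc1ccc(C(=O)Cc2cc(O)c(C(=O)CCC(C)C)c(O)c2)cc1 | target

**Step count**
Total steps: 10 (steps 1–4 make the cyclobutenone, steps 5–6 the alkyne, steps 7–10 the union and endgame).
Longest linear sequence: 8 steps (1, 2, 3, 4, 7, 8, 9, 10).

**Steps most likely to fail**

1. Step 7 (benzannulation). The ketene–alkyne cycloaddition may be slow at the hindered, inductively deactivated ynol ether, so that the vinylketene is lost to oligomerisation or to acylation of the product phenol. Prolonged heating may also cause thermal loss of silanol from the ortho-hydroxybenzylic silyl ether. The fallback abandons the annulation and uses directed ortho-metalation on a bought resorcinol dimethyl ether; it sets out from 1 (and uses 11) and comes back to the route at 21. Commercial 3,5-dimethoxybenzyl chloride and Mg in THF give (3,5-dimethoxybenzyl)magnesium chloride F1, which adds to 1 to give 2-(3,5-dimethoxyphenyl)-1-(4-methoxyphenyl)ethan-1-ol F2. TBSCl and imidazole then give tert-butyl{[2-(3,5-dimethoxyphenyl)-1-(4-methoxyphenyl)ethyl]oxy}dimethylsilane F3. n-BuLi with TMEDA in THF at 0 °C should lithiate the position between the two methoxy groups to give {4-[2-(tert-butyldimethylsilyloxy)-2-(4-methoxyphenyl)ethyl]-2,6-dimethoxyphenyl}lithium F4, which is trapped with 11 to give 1-{4-[2-(tert-butyldimethylsilyloxy)-2-(4-methoxyphenyl)ethyl]-2,6-dimethoxyphenyl}-4-methylpentan-1-ol F5. TBAF gives 1-{4-[2-hydroxy-2-(4-methoxyphenyl)ethyl]-2,6-dimethoxyphenyl}-4-methylpentan-1-ol F6, and Dess–Martin periodinane with NaHCO3 gives 1-{2,6-dimethoxy-4-[2-(4-methoxyphenyl)-2-oxoethyl]phenyl}-4-methylpentan-1-one F7. One equivalent of BCl3 at −78 °C then cleaves one of the two chelated methyl ethers and delivers 21.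

2. Step 3 (dichloroketene cycloaddition). ZnCl2 may ionise the para-methoxybenzylic silyl ether (loss of silanol and elimination towards the enyne), or the ketene may oligomerise faster than it adds to the alkyne. The fallback replaces the ketene by a keteniminium salt, which needs no zinc and no dechlorination; it sets out from 5 and comes back to the route at 9, so step 4 is bypassed as well. N,N-Dimethylacetamide, Tf2O and 2,4,6-collidine in 1,2-dichloroethane give N-ethenylidene-N-methylmethanaminium trifluoromethanesulfonate F8. This adds to alkyne 5 in a [2+2] cycloaddition to give N-{3-[2-(tert-butyldimethylsilyloxy)-2-(4-methoxyphenyl)ethyl]cyclobut-2-en-1-ylidene}-N-methylmethanaminium trifluoromethanesulfonate F9, and hydrolysis with aqueous NaHCO3 should release 9.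

3. Step 9 (double MnO2 oxidation). Oxidation of the hindered C4 carbinol, flanked by OH and OMe, may stall, and the free electron-rich phenol may undergo oxidative coupling or ionisation to a quinone methide on the oxide surface. The fallback caps the phenol before the carbinols are unveiled, so that a general alcohol oxidant can be used; it sets out from 19 and comes back to the route at 21. MOMCl and i-Pr2NEt in CH2Cl2 give tert-butyl{1-[4-{2-(tert-butyldimethylsilyloxy)-2-(4-methoxyphenyl)ethyl}-2-methoxy-6-(methoxymethoxy)phenyl]-4-methylpentoxy}dimethylsilane F10. TBAF gives 1-{4-[2-hydroxy-2-(4-methoxyphenyl)ethyl]-2-methoxy-6-(methoxymethoxy)phenyl}-4-methylpentan-1-ol F11, and Dess–Martin periodinane with NaHCO3 gives 1-{2-methoxy-6-(methoxymethoxy)-4-[2-(4-methoxyphenyl)-2-oxoethyl]phenyl}-4-methylpentan-1-one F12. HCl in MeOH then removes the acetal to give 21.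

**Further compounds**
F1 | step 7 | (3,5-dimethoxybenzyl)magnesium chloride | COc1cc(C[Mg]Cl)cc(OC)c1
F2 | step 7 | 2-(3,5-dimethoxyphenyl)-1-(4-methoxyphenyl)ethan-1-ol (racemic) | COc1ccc(C(O)Cc2cc(OC)cc(OC)c2)cc1
F3 | step 7 | tert-butyl{[2-(3,5-dimethoxyphenyl)-1-(4-methoxyphenyl)ethyl]oxy}dimethylsilane (racemic) | COc1ccc(C(Cc2cc(OC)cc(OC)c2)O[Si](C)(C)C(C)(C)C)cc1
F4 | step 7 | {4-[2-(tert-butyldimethylsilyloxy)-2-(4-methoxyphenyl)ethyl]-2,6-dimethoxyphenyl}lithium (racemic) | COc1ccc(C(Cc2cc(OC)c([Li])c(OC)c2)O[Si](C)(C)C(C)(C)C)cc1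
F5 | step 7 | 1-{4-[2-(tert-butyldimethylsilyloxy)-2-(4-methoxyphenyl)ethyl]-2,6-dimethoxyphenyl}-4-methylpentan-1-ol (diastereomer mixture) | COc1ccc(C(Cc2cc(OC)c(C(O)CCC(C)C)c(OC)c2)O[Si](C)(C)C(C)(C)C)cc1
F6 | step 7 | 1-{4-[2-hydroxy-2-(4-methoxyphenyl)ethyl]-2,6-dimethoxyphenyl}-4-methylpentan-1-ol (diastereomer mixture) | COc1ccc(C(O)Cc2cc(OC)c(C(O)CCC(C)C)c(OC)c2)cc1
F7 | step 7 | 1-{2,6-dimethoxy-4-[2-(4-methoxyphenyl)-2-oxoethyl]phenyl}-4-methylpentan-1-one | COc1ccc(C(=O)Cc2cc(OC)c(C(=O)CCC(C)C)c(OC)c2)cc1
F8 | step 3 | N-ethenylidene-N-methylmethanaminium trifluoromethanesulfonate | C=C=[N+](C)C.[O-]S(=O)(=O)C(F)(F)F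
F9 | step 3 | N-{3-[2-(tert-butyldimethylsilyloxy)-2-(4-methoxyphenyl)ethyl]cyclobut-2-en-1-ylidene}-N-methylmethanaminium trifluoromethanesulfonate (racemic) | COc1ccc(C(CC2=CC(=[N+](C)C)C2)O[Si](C)(C)C(C)(C)C)cc1.[O-]S(=O)(=O)C(F)(F)F
F10 | step 9 | tert-butyl{1-[4-{2-(tert-butyldimethylsilyloxy)-2-(4-methoxyphenyl)ethyl}-2-methoxy-6-(methoxymethoxy)phenyl]-4-methylpentoxy}dimethylsilane (diastereomer mixture) | COCOc1cc(CC(O[Si](C)(C)C(C)(C)C)c2ccc(OC)cc2)cc(OC)c1C(CCC(C)C)O[Si](C)(C)C(C)(C)C
F11 | step 9 | 1-{4-[2-hydroxy-2-(4-methoxyphenyl)ethyl]-2-methoxy-6-(methoxymethoxy)phenyl}-4-methylpentan-1-ol (diastereomer mixture) | COCOc1cc(CC(O)c2ccc(OC)cc2)cc(OC)c1C(O)CCC(C)C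
F12 | step 9 | 1-{2-methoxy-6-(methoxymethoxy)-4-[2-(4-methoxyphenyl)-2-oxoethyl]phenyl}-4-methylpentan-1-one | COCOc1cc(CC(=O)c2ccc(OC)cc2)cc(OC)c1C(=O)CCC(C)C
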